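At early times two flasks charged with the same L hold equal c(L) and equal c(Q) whenever they have made equal Q. So if the rate goes with a working amount of J, their curves are one curve on two clocks, and the ratio of their times to one amount of Q is the ratio of their rates.

| flask | L | J | time |
|---|---|---|---|
| south-west | 0.0500 M | 0.00100 M |  |
| south | 0.0300 M | 0.00100 M |  |
| east | 0.0500 M | 0.00300 M |  |
| north | 0.0750 M | 0.00100 M |  |
| north-west | 0.0170 M | 0.00200 M | 34 min |

| south-west run: time / min | south-west run: [Q] / M | south run: time / min | south run: [Q] / M | east run: time / min | east run: [Q] / M | north run: time / min | north run: [Q] / M |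
|---|---|---|---|---|---|---|---|
| 1.5 | 0.00162 | 1.5 | 0.00162 | 1.5 | 0.00638 | 1.5 | 0.00201 |
| 4.6 | 0.00433 | 4.6 | 0.00293 | 4.6 | 0.01539 | 4.6 | 0.00556 |
| 8.8 | 0.00780 | 8.8 | 0.00519 | 8.8 | 0.02365 | 8.8 | 0.00987 |
| 14 | 0.01103 | 14 | 0.00786 | 14 | 0.02997 | 14 | 0.01427 |
| 20 | 0.01464 | 20 | 0.01007 | 20 | 0.03516 | 20 | 0.01844 |
| 27 | 0.01754 | 27 | 0.01272 | 27 | 0.03904 | 27 | 0.02283 |
| 34 | 0.02002 | 34 | 0.01413 | 34 | 0.04168 | 34 | 0.02659 |

(scatter of a reading: 2 × 10⁻⁴ M)

1. how the opening rate goes with [J] round the charge of the south-west run: the exponent of the rate at two percent of L gone to Q
2. how the opening rate goes with [L] round the charge of the south-west run: the exponent of the rate at two percent of L gone to Q (one fixed amount of Q, the same in the runs compared)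
3. the south run starts with 0.0200 M less of L than the south-west run, and with no Q. Compared where both hold the same amount of L, once fifteen percent of what the south run was charged with has turned into Q, is the south run faster, slower or alike (within a tenth)?
4. Q in the north-west run at 34 min, as a share of the L charged

- Overall: L -> Q, with J as catalyst.
- Constant volume, constant temperature.
- What is held in complexes is read along with the free species.
- An order is taken over about fifteen percent of the charge, up and down.

1. The east run holds 0.01539 M at 4.6 min, and the south-west run, interpolated, reaches that amount at 21.8 min. The east clock therefore runs 4.74 times as fast, a factor greater than the ratio of the J charges, 3.00.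

2. Such a factor follows if each flask loses a fixed amount of J before anything turns over. This amount is the dead charge, the c(J) subtracted from every charge to leave the working J, and the two clocks give it as 4.65 × 10⁻⁴ M, about half of the south-west charge.

3. With rate proportional to c(J) minus the dead charge, the logarithmic slope at the south-west charge is that charge over its working J, 1.87. The exponent of 1.42 from the two charges is a mean over the whole span.

4. The south run has the nearest L charge, and 52.9% of it remains at 34 min. The north-west clock runs 2.87 times as fast, so multiplying the logarithm of that share by this factor gives 83.9% turned.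

5. The weak link is the L charge, which step 4 ignores. Between the south-west and south runs, the logarithm of the remaining share at equal time grows as the charge falls, with power 0.429. Carried down to the north-west charge, this gives 90.3%. That power is stretched beyond the runs, so the figure committed to is the middle, 87.1%.

The forecast stands at 1.4 and 0.65 for the exponents, faster for the south run and 80% for the north-west run. Its ground for J is “a 4.7-fold rise for 3× J, giving an order near 1.4”. The reckoning here differs from it on the J exponent and on the north-west share, and makes no estimate of its own for the L exponent or the south run.

The north-west run reaches 85.7% of its charge, the exponents are 1.9 for J and 0.67 for L, and the south run is faster.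

    J + L ⇌ JL (71.40 M⁻¹ min⁻¹, 0.4920 min⁻¹)
    JL → Q + J (5.796 min⁻¹)
    J + Oz → Wy
    J + Q ⇌ JQ, settled at all times (74.60 M⁻¹)

At one amount of Q made, the east run goes 4.5 times as fast as the south-west run. Taken as J lost to Oz, a stoichiometric poison, the dead charge leaves 5.35 × 10⁻⁴ M of J, bound forms counted, in the north run, where 0.0014 M min⁻¹ then comes to 2.53 min⁻¹ per working J, faster than the 1.88 min⁻¹ of the east run.

All runs stem from a simulated flask with constants of no real substance, noise included.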